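Late on, the Wednesday's run stands flat and the Monday's run is slowing, with the same charge of coupling partner and the same catalyst. At its last reading the Monday's run has 57.5% of that partner's charge as target. The flat stretch of the Wednesday's run averages 0.126 M, which is 87.5% of the same charge.

in all of them: free catalyst 0.00360 M

| flask | starting material | coupling partner | time |
|---|---|---|---|
| Monday's | 0.120 M | 0.144 M |  |
| Thursday's | 0.0480 M | 0.0720 M |  |
| Wednesday's | 0.360 M | 0.144 M |  |
| Sunday's | 0.120 M | 0.144 M | 55 min |

| run | time / min | [target] / M |
|---|---|---|
| Monday's run | 3.7 | 0.0405 |
| Monday's run | 7.3 | 0.0614 |
| Monday's run | 11 | 0.0722 |
| Monday's run | 15 | 0.0785 |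
| Monday's run | 18 | 0.0809 |
| Monday's run | 22 | 0.0828 |
| Thursday's run | 3.7 | 0.0064 |
| Thursday's run | 7.3 | 0.0122 |
| Thursday's run | 11 | 0.0163 |
| Thursday's run | 15 | 0.0182 |
| Thursday's run | 18 | 0.0195 |
| Thursday's run | 22 | 0.0206 |
| Wednesday's run | 3.7 | 0.1103 |
| Wednesday's run | 7.3 | 0.1252 |
| Wednesday's run | 11 | 0.1267 |
| Wednesday's run | 15 | 0.1256 |
| Wednesday's run | 18 | 0.1265 |
| Wednesday's run | 22 | 0.1254 |

(each reading ± 6 × 10⁻⁴ M)

- Overall: starting material + coupling partner -> target, with free catalyst as catalyst.
- Constant volume, constant temperature.
- An order is taken over about fifteen percent of the charge, up and down.

- apparent order in [starting material] of the starting rate, round the charge of the Monday's run (the rate where two percent of its starting material have turned into target) (one fixed amount of target, the same in the runs compared)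
- apparent order in [coupling partner] of the starting rate, round the charge of the Monday's run (the rate where two percent of its starting material have turned into target)
- the Thursday's run starts with 0.0720 M less of starting material and of coupling partner than the Monday's run, and with no target. Compared where both hold the same amount of starting material, once fifteen percent of what the Thursday's run was charged with has turned into target, is the Thursday's run faster, slower or alike (within a tenth)?
- target in the Sunday's run at 55 min, as a share of the starting material charged

Our zero of the scale is a flask with no side path, where the two partners go one to one until the limiting reagent is used up. Against that, the Wednesday's run falls 12.5% short of its partner charge, with 65.0% of its starting material still present.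

We bet on a race. Each coupling partner either couples or is lost at a steady rate of its own. We let coupling scale with starting material: at the first reading the Wednesday's run has made 2.72 times the target of the Monday's run, for 3.00 times the charge, which reads as an order of 0.912, and we take it as first order.

Integrating the race to its end, with everything in fractions of the Monday's starting-material charge, gives: partner charged = target + b × ln(starting material charged / starting material left). The Wednesday's run then gives b = 0.347. This b is the break-even level, the fraction of starting material at which coupling and loss take partner equally fast.

For the Sunday's run the partner charge is 1.20. Two averaged steps from the last Monday's reading give 74.2%, then 73.6%, and we take that as the end of the race.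

The forecast says 1.4 (1.1 to 1.7) in starting material and 1 (0.7 to 1.4) in coupling partner. It calls the Thursday's run faster, “pointing to reversal, inhibition or catalyst decay”, and gives 70.5% (68% to 73%). Our figure lies above the top of that range.

The flask gives orders of 1.0 and 1.0, the Thursday's run faster by a factor of 1.8, and 71.1% for the Sunday's run, 2.5 percentage points below our figure.

    2 free catalyst ⇌ catalyst dimer, settled at all times (4760 M⁻¹)
    catalyst dimer + starting material + coupling partner → target + catalyst dimer (450.6 M⁻² min⁻¹)
    coupling partner → lost reagent (0.06720 min⁻¹)
    starting material + coupling partner + target → 2 target (16.98 M⁻² min⁻¹)

Put into the rule as the end of the race, the Sunday's result reads back b = 0.395, against 0.347 from the Wednesday's run. The simulated Sunday's run without the step from coupling partner to lost reagent has no such level, so it comes close to our zero of the scale, with 99.3% as target. That step is the main reason the Sunday's run ends at 71.1%: it costs 28 points, which is 98% of what is missing.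

(The data were computed from invented constants, noise included.)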